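## Retrosynthetic overview

- Numbering used below: C1 = ring CH, C2→C14 round the ring through C3=C4(CH2OH), C7=C8(CH3), C11=C12(CH3); C15 = carbinol carbon. PMB = 4-methoxybenzyl, TES = SiEt3, TBS = SiMe2tBu.
- Only one ring is formed, and it is formed last: the 14-membered ring is closed at C5–C6 by intramolecular alkylation of a C6 allylic sulfone with a C5 allylic bromide, then Pd-catalysed desulfonylation and desilylation.
- C3=C4 and its CH2OH: a lipase mono-acetylates a 2-alkylidenepropane-1,3-diol on the arm trans to C2 (that arm becomes C5, the untouched arm is the CH2OH of the target). The diol comes from a C3 aldehyde by Knoevenagel condensation and reduction.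
- C13–C14: alkylation of sulfone 7 (C1, C2, C3, C14, C15 and side chain) with the (Z)-allylic bromide 17 (C6–C13), then reductive desulfonylation.
- 7: geraniol, Sharpless epoxidation (sets C1 and C15 together), vinyl-cuprate opening. 17: geraniol, terminal alkene cleavage, Still–Gennari olefination (11Z).

Assumption: the target is read from the SMILES as (1R,15R) with CH2OH cis to C2 on C3=C4, 7E and 11Z; numbered compounds are substrates, intermediates and carbon building blocks, other reagents are given in their step, and salts formed by simple deprotonation are not numbered separately.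

## Route

Step 1
Reactants: 1 geraniol
Product: 2 (2R,3R)-2,3-epoxygeraniol
Conditions: Ti(OiPr)4 (5 mol %), D-(−)-diethyl tartrate (7 mol %), t-BuOOH, 4 Å MS, CH2Cl2, −20 °C
Reagents that add atoms: tert-butyl hydroperoxide, CC(C)(C)OO
Why: Katsuki–Sharpless asymmetric epoxidation, in which the Ti–D-(−)-tartrate catalyst delivers oxygen to one face of the allylic-alcohol alkene only, setting both future stereocentres (C1 and C15) as the (2R,3R)-epoxide in about 90–95% ee and leaving the remote alkene untouched.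

Step 2
Reactants: 2 (2R,3R)-2,3-epoxygeraniol; 3 vinylmagnesium bromide
Product: 4 (2S,3R)-2-ethenyl-3,7-dimethyloct-6-ene-1,3-diol
Conditions: 3 (4 equiv), CuI (0.3 equiv), THF/Et2O, −40 → 0 °C; aq NH4Cl
Reagents that add atoms: none
Why: Copper-mediated SN2 epoxide opening, in which the vinyl cuprate attacks the only non-quaternary epoxide carbon anti to oxygen, so the future C1 is inverted to the required configuration while the C15–O bond and its configuration are untouched.

Step 3
Reactants: 4 (2S,3R)-2-ethenyl-3,7-dimethyloct-6-ene-1,3-diol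
Product: 5 (3R,4R)-4,8-dimethyl-3-[(phenylsulfanyl)methyl]nona-1,7-dien-4-ol
Conditions: PhSSPh, n-Bu3P, THF, rt
Reagents that add atoms: diphenyl disulfide, c1ccc(SSc2ccccc2)cc1
Why: Hata thioetherification (Mitsunobu-type), in which Bu3P/PhSSPh activates only the primary alcohol for SN2 displacement by thiolate while the tertiary alcohol is inert.

Step 4
Reactants: 5 (3R,4R)-4,8-dimethyl-3-[(phenylsulfanyl)methyl]nona-1,7-dien-4-ol
Product: 6 triethylsilyl ether of 5
Conditions: TESOTf, 2,6-lutidine, CH2Cl2, −78 → 0 °C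
Reagents that add atoms: triethylsilyl trifluoromethanesulfonate, CC[Si](CC)(CC)OS(=O)(=O)C(F)(F)F
Why: Silyl triflate silylation masks the hindered tertiary alcohol so that it cannot be alkylated or quench base in the later carbanion steps.

Step 5
Reactants: 6 triethylsilyl ether of 5
Product: 7 sulfone {[(3R,4R)-3-[(benzenesulfonyl)methyl]-4,8-dimethylnona-1,7-dien-4-yl]oxy}triethylsilane
Conditions: (NH4)6Mo7O24·4H2O (10 mol %), 30% H2O2, EtOH, 0 °C → rt
Reagents that add atoms: hydrogen peroxide, OO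
Why: Molybdate-catalysed peroxide oxidation takes the sulfide to the sulfone much faster than it epoxidises the isolated alkenes.

Step 6
Reactants: 1 geraniol
Product: 8 geranyl 4-methoxybenzyl ether
Conditions: NaH, PMBCl, n-Bu4NI (cat.), THF/DMF, 0 °C → rt
Reagents that add atoms: 4-methoxybenzyl chloride, COc1ccc(CCl)cc1
Why: Williamson etherification protects the allylic alcohol as a PMB ether that survives base, hydride and dissolving metal and is removed oxidatively later.

Step 7
Reactants: 8 geranyl 4-methoxybenzyl ether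
Product: 9 6,7-epoxide of 8 (racemic)
Conditions: mCPBA (1.05 equiv), NaHCO3, CH2Cl2, −20 → 0 °C
Reagents that add atoms: 3-chloroperoxybenzoic acid, OOC(=O)c1cccc(Cl)c1
Why: Prilezhaev epoxidation is regioselective for the remote and more electron-rich alkene because the allylic oxygen deactivates the 2,3-alkene, and the racemic epoxide carbon is destroyed in step 8.

Step 8
Reactants: 9 6,7-epoxide of 8 (racemic)
Product: 11 (4E)-6-[(4-methoxybenzyl)oxy]-4-methylhex-4-enal, via diol 10 (not isolated)
Conditions: H5IO6, THF/H2O, 0 °C → rt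
Reagents that add atoms: none
Why: Acid-mediated epoxide hydrolysis followed by Malaprade periodate glycol cleavage excises acetone and leaves the C11 aldehyde with the E alkene intact.

Step 9
Reactants: 12 methyl [bis(2,2,2-trifluoroethoxy)phosphoryl]acetate
Product: 13 methyl 2-[bis(2,2,2-trifluoroethoxy)phosphoryl]propanoate (racemic)
Conditions: KOt-Bu (1.0 equiv), MeI, THF, 0 °C → rt
Reagents that add atoms: iodomethane, CI
Why: C-alkylation of the stabilised phosphonoacetate anion with methyl iodide gives the α-methyl Still–Gennari reagent from an achiral precursor.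

Step 10
Reactants: 11 (4E)-6-[(4-methoxybenzyl)oxy]-4-methylhex-4-enal; 13 methyl 2-[bis(2,2,2-trifluoroethoxy)phosphoryl]propanoate
Product: 14 methyl (2Z,6E)-8-[(4-methoxybenzyl)oxy]-2,6-dimethylocta-2,6-dienoate
Conditions: 13, KHMDS, 18-crown-6, THF, −78 °C; then 11
Reagents that add atoms: none
Why: Still–Gennari olefination, in which the crown-ether-separated potassium enolate of the trifluoroethyl phosphonate adds under kinetic control and eliminates fast to the (Z)-α-methyl enoate, fixing the 11Z alkene.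

Step 11
Reactants: 14 methyl (2Z,6E)-8-[(4-methoxybenzyl)oxy]-2,6-dimethylocta-2,6-dienoate
Product: 15 (2Z,6E)-8-[(4-methoxybenzyl)oxy]-2,6-dimethylocta-2,6-dien-1-ol
Conditions: DIBAL-H (2.5 equiv), CH2Cl2, −78 °C; Rochelle salt
Reagents that add atoms: none
Why: DIBAL 1,2-reduction of the enoate gives the (Z)-allylic alcohol without touching the ether or the alkene geometry.

Step 12
Reactants: 15 (2Z,6E)-8-[(4-methoxybenzyl)oxy]-2,6-dimethylocta-2,6-dien-1-ol
Product: 17 1-({[(2E,6Z)-8-bromo-3,7-dimethylocta-2,6-dien-1-yl]oxy}methyl)-4-methoxybenzene, via allylic mesylate 16 (not isolated)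
Conditions: MsCl, Et3N, THF, −40 °C; then LiBr, −40 → 0 °C
Reagents that add atoms: lithium bromide, [Li+].[Br-]; methanesulfonyl chloride, CS(=O)(=O)Cl (its atoms stay in 16 only)
Why: Mesylation followed by SN2 displacement with bromide gives the primary allylic bromide with the Z geometry retained.

Step 13
Reactants: 7 sulfone; 17 (2E,6Z)-allylic bromide
Product: 18 C14-sulfonyl seco-tetraene (C14 epimers)
Conditions: 7, n-BuLi, THF, −78 °C; then 17, HMPA, −78 → −20 °C
Reagents that add atoms: none
Why: SN2 alkylation of the α-sulfonyl carbanion of 7 with a reactive primary allylic bromide forms the C13–C14 bond, C1 and C15 are not involved, and the new C14 centre is removed in step 14.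

Step 14
Reactants: 18 C14-sulfonyl seco-tetraene
Product: 19 seco-tetraene with C1 vinyl group
Conditions: 6% Na(Hg), Na2HPO4, MeOH/THF, −20 → 0 °C
Reagents that add atoms: none
Why: Reductive desulfonylation by electron transfer from sodium amalgam replaces the non-allylic C14–S bond by C–H and leaves the alkenes and both stereocentres in place.

Step 15
Reactants: 19 seco-tetraene with C1 vinyl group
Product: 21 C3 primary alcohol, via B-alkyl-9-BBN borane 20 (not isolated)
Conditions: 9-BBN, THF, 0 °C → rt; then NaOH, 30% H2O2, 0 °C → rt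
Reagents that add atoms: hydrogen peroxide, OO; 9-borabicyclo[3.3.1]nonane, B1C2CCCC1CCC2 (boron stays in 20 only)
Why: Anti-Markovnikov hydroboration–oxidation, in which 9-BBN reacts only with the monosubstituted vinyl group and places boron on the terminal carbon, which oxidation converts into the C3 alcohol.

Step 16
Reactants: 21 C3 primary alcohol
Product: 22 C3 aldehyde
Conditions: Dess–Martin periodinane, NaHCO3, CH2Cl2, 0 °C → rt
Reagents that add atoms: none
Why: Dess–Martin oxidation gives the aldehyde under buffered conditions, and C1 is β to the carbonyl so it cannot epimerise by enolisation.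

Step 17
Reactants: 22 C3 aldehyde; 23 dimethyl malonate
Product: 24 alkylidene malonate C3H=C4(CO2Me)2
Conditions: 23, piperidine (cat.), AcOH (cat.), 4 Å MS, CH2Cl2, rt
Reagents that add atoms: none
Why: Knoevenagel condensation builds C4 with two identical ester arms, so no alkene geometry has to be controlled at this stage.

Step 18
Reactants: 24 alkylidene malonate
Product: 25 2-alkylidenepropane-1,3-diol C3H=C4(CH2OH)2
Conditions: DIBAL-H (5 equiv), CH2Cl2, −78 → −20 °C; Rochelle salt
Reagents that add atoms: none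
Why: DIBAL 1,2-reduction of both conjugated esters gives the symmetrical allylic diol that is the substrate of the enzymatic step.

Step 19
Reactants: 25 2-alkylidenepropane-1,3-diol
Product: 26 mono-acetate with CH2OAc trans to C2 and free CH2OH cis to C2
Conditions: lipase (Burkholderia cepacia lipase, immobilised), vinyl acetate (3 equiv), THF, 25 °C, stopped when 25 is consumed
Reagents that add atoms: vinyl acetate, CC(=O)OC=C
Why: Lipase-catalysed irreversible transesterification, in which the enzyme acylates only the less hindered hydroxymethyl group trans to the C2 chain, so the acetylated carbon becomes C5 and the free CH2OH is the one cis to C2, which fixes the geometry of the C3=C4 alkene of the target.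

Step 20
Reactants: 26 mono-acetate
Product: 27 TBS ether of 26
Conditions: TBSCl, imidazole, CH2Cl2, 0 °C → rt
Reagents that add atoms: tert-butyldimethylsilyl chloride, CC(C)(C)[Si](C)(C)Cl
Why: Silylation of the remaining primary allylic alcohol protects the future C4 hydroxymethyl group.

Step 21
Reactants: 27 TBS ether of 26
Product: 28 C6 allylic alcohol
Conditions: DDQ, CH2Cl2/pH 7 buffer (10:1), 0 °C
Reagents that add atoms: none
Why: Oxidative PMB cleavage by DDQ (hydride abstraction then hydrolysis) frees the C6 alcohol without touching the silyl ethers, the acetate or the alkenes.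

Step 22
Reactants: 28 C6 allylic alcohol
Product: 30 C6 allylic bromide, via C6 mesylate 29 (not isolated)
Conditions: MsCl, Et3N, THF, −40 °C; then LiBr, −40 → 0 °C
Reagents that add atoms: lithium bromide, [Li+].[Br-]; methanesulfonyl chloride, CS(=O)(=O)Cl (its atoms stay in 29 only)
Why: Mesylation and SN2 bromide displacement give the geranyl-type primary allylic bromide with the 7E geometry retained.

Step 23
Reactants: 30 C6 allylic bromide
Product: 31 C6 allylic phenyl sulfone
Conditions: PhSO2Na, DMF, 0 °C → rt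
Reagents that add atoms: sodium benzenesulfinate, [Na+].[O-]S(=O)c1ccccc1
Why: SN2 S-alkylation of sulfinate by the allylic bromide installs the carbanion-stabilising sulfone at C6.

Step 24
Reactants: 31 C6 allylic phenyl sulfone
Product: 32 C5 allylic alcohol
Conditions: K2CO3 (0.3 equiv), MeOH, 0 °C
Reagents that add atoms: none
Why: Base-catalysed transesterification (methanolysis) removes the acetate and frees the C5 alcohol while the silyl ethers and the sulfone are untouched.

Step 25
Reactants: 32 C5 allylic alcohol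
Product: 34 C5 allylic bromide, via C5 mesylate 33 (not isolated)
Conditions: MsCl, Et3N, THF, −40 °C; then LiBr, −40 → 0 °C
Reagents that add atoms: lithium bromide, [Li+].[Br-]; methanesulfonyl chloride, CS(=O)(=O)Cl (its atoms stay in 33 only)
Why: Mesylation and SN2 bromide displacement turn C5 into the allylic bromide and preserve the alkene geometry set in the lipase step.

Step 26
Reactants: 34 C5 allylic bromide
Product: 35 macrocyclic C6 sulfone (C6 epimers)
Conditions: KHMDS (1.3 equiv), THF (0.002 M), slow addition of 34, −78 → 0 °C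
Reagents that add atoms: none
Why: Intramolecular SN2 alkylation of the allylic α-sulfonyl carbanion by the C5 allylic bromide at high dilution closes the 14-membered ring without touching any stereocentre or alkene geometry, and the C6 epimers converge in step 27.

Step 27
Reactants: 35 macrocyclic C6 sulfone
Product: 36 bis-silyl ether of the target
Conditions: PdCl2(dppp) (10 mol %), LiBHEt3, THF, 0 °C
Reagents that add atoms: none
Why: Palladium-catalysed reductive desulfonylation, in which Pd(0) ionises the allylic sulfone to a π-allyl complex and hydride is delivered to the less substituted terminus C6, keeping the trisubstituted 7E alkene in place.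

Step 28
Reactants: 36 bis-silyl ether of the target
Product: 37 (2R)-2-[(1R,3Z,7E,11Z)-4-(hydroxymethyl)-8,12-dimethylcyclotetradeca-3,7,11-trien-1-yl]-6-methylhept-5-en-2-ol
Conditions: TBAF, THF, rt → 45 °C
Reagents that add atoms: none
Why: Fluoride-mediated desilylation removes both silyl ethers and gives the target with C1 and C15 unchanged since step 2.

## Compound list

1 | geraniol, (2E)-3,7-dimethylocta-2,6-dien-1-ol | CC(C)=CCC/C(C)=C/CO | starting material
2 | [(2R,3R)-3-methyl-3-(4-methylpent-3-en-1-yl)oxiran-2-yl]methanol | CC(C)=CCC[C@@]1(C)O[C@@H]1CO | intermediate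
3 | vinylmagnesium bromide | C=C[Mg]Br | starting material
4 | (2S,3R)-2-ethenyl-3,7-dimethyloct-6-ene-1,3-diol | CC(C)=CCC[C@@](C)(O)[C@H](CO)C=C | intermediate
5 | (3R,4R)-4,8-dimethyl-3-[(phenylsulfanyl)methyl]nona-1,7-dien-4-ol | CC(C)=CCC[C@@](C)(O)[C@H](CSc1ccccc1)C=C | intermediate
6 | triethyl{[(3R,4R)-4,8-dimethyl-3-[(phenylsulfanyl)methyl]nona-1,7-dien-4-yl]oxy}silane | CC(C)=CCC[C@@](C)(O[Si](CC)(CC)CC)[C@H](CSc1ccccc1)C=C | intermediate
7 | {[(3R,4R)-3-[(benzenesulfonyl)methyl]-4,8-dimethylnona-1,7-dien-4-yl]oxy}triethylsilane | CC(C)=CCC[C@@](C)(O[Si](CC)(CC)CC)[C@H](CS(=O)(=O)c1ccccc1)C=C | intermediate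
8 | 1-({[(2E)-3,7-dimethylocta-2,6-dien-1-yl]oxy}methyl)-4-methoxybenzene | CC(C)=CCC/C(C)=C/COCc1ccc(OC)cc1 | intermediate
9 | 3-{(3E)-5-[(4-methoxybenzyl)oxy]-3-methylpent-3-en-1-yl}-2,2-dimethyloxirane (racemic) | CC1(C)OC1CC/C(C)=C/COCc1ccc(OC)cc1 | intermediate
10 | (6E)-8-[(4-methoxybenzyl)oxy]-2,6-dimethyloct-6-ene-2,3-diol (racemic; not isolated) | CC(C)(O)C(O)CC/C(C)=C/COCc1ccc(OC)cc1 | intermediate
11 | (4E)-6-[(4-methoxybenzyl)oxy]-4-methylhex-4-enal | O=CCC/C(C)=C/COCc1ccc(OC)cc1 | intermediate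
12 | methyl [bis(2,2,2-trifluoroethoxy)phosphoryl]acetate | COC(=O)CP(=O)(OCC(F)(F)F)OCC(F)(F)F | starting material
13 | methyl 2-[bis(2,2,2-trifluoroethoxy)phosphoryl]propanoate (racemic) | COC(=O)C(C)P(=O)(OCC(F)(F)F)OCC(F)(F)F | intermediate
14 | methyl (2Z,6E)-8-[(4-methoxybenzyl)oxy]-2,6-dimethylocta-2,6-dienoate | COC(=O)/C(C)=C\CC/C(C)=C/COCc1ccc(OC)cc1 | intermediate
15 | (2Z,6E)-8-[(4-methoxybenzyl)oxy]-2,6-dimethylocta-2,6-dien-1-ol | OC/C(C)=C\CC/C(C)=C/COCc1ccc(OC)cc1 | intermediate
16 | (2Z,6E)-8-[(4-methoxybenzyl)oxy]-2,6-dimethylocta-2,6-dien-1-yl methanesulfonate (not isolated) | CS(=O)(=O)OC/C(C)=C\CC/C(C)=C/COCc1ccc(OC)cc1 | intermediate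
17 | 1-({[(2E,6Z)-8-bromo-3,7-dimethylocta-2,6-dien-1-yl]oxy}methyl)-4-methoxybenzene | BrC/C(C)=C\CC/C(C)=C/COCc1ccc(OC)cc1 | intermediate
18 | C14-sulfonyl seco-tetraene: 7 with one C14–H replaced by the (2Z,6E)-8-[(4-methoxybenzyl)oxy]-2,6-dimethylocta-2,6-dien-1-yl group; (1R,15R), C14 epimers | CC(C)=CCC[C@@](C)(O[Si](CC)(CC)CC)[C@H](C(S(=O)(=O)c1ccccc1)C/C(C)=C\CC/C(C)=C/COCc1ccc(OC)cc1)C=C | intermediate
19 | seco-tetraene (1R,15R): C1 bears vinyl (C2=C3), C15(CH3)(OTES)(4-methylpent-3-enyl) and the chain C14H2–C13H2–C12(CH3)=C11H–C10H2–C9H2–C8(CH3)=C7H–C6H2–OPMB with 11Z and 7E | CC(C)=CCC[C@@](C)(O[Si](CC)(CC)CC)[C@H](CC/C(C)=C\CC/C(C)=C/COCc1ccc(OC)cc1)C=C | intermediate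
20 | B-alkyl-9-BBN adduct of 19, boron on C3 (not isolated) | CC(C)=CCC[C@@](C)(O[Si](CC)(CC)CC)[C@H](CC/C(C)=C\CC/C(C)=C/COCc1ccc(OC)cc1)CCB1C2CCCC1CCC2 | intermediate
21 | C3 primary alcohol: 19 with CH2CH2OH in place of the vinyl group | CC(C)=CCC[C@@](C)(O[Si](CC)(CC)CC)[C@H](CC/C(C)=C\CC/C(C)=C/COCc1ccc(OC)cc1)CCO | intermediate
22 | C3 aldehyde: 21 with CH2CHO in place of CH2CH2OH | CC(C)=CCC[C@@](C)(O[Si](CC)(CC)CC)[C@H](CC/C(C)=C\CC/C(C)=C/COCc1ccc(OC)cc1)CC=O | intermediate
23 | dimethyl malonate | COC(=O)CC(=O)OC | starting material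
24 | alkylidene malonate: C2H2–C3H=C4(CO2Me)2 in place of the aldehyde of 22 | CC(C)=CCC[C@@](C)(O[Si](CC)(CC)CC)[C@H](CC/C(C)=C\CC/C(C)=C/COCc1ccc(OC)cc1)CC=C(C(=O)OC)C(=O)OC | intermediate
25 | 2-alkylidenepropane-1,3-diol: C3H=C4(CH2OH)2 | CC(C)=CCC[C@@](C)(O[Si](CC)(CC)CC)[C@H](CC/C(C)=C\CC/C(C)=C/COCc1ccc(OC)cc1)CC=C(CO)CO | intermediate
26 | mono-acetate: C3H=C4(CH2OH)(CH2OAc), CH2OAc (C5) trans to C2, CH2OH cis to C2 | CC(C)=CCC[C@@](C)(O[Si](CC)(CC)CC)[C@H](CC/C(C)=C\CC/C(C)=C/COCc1ccc(OC)cc1)C/C=C(\CO)COC(C)=O | intermediate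
27 | TBS ether of 26: C4–CH2OTBS cis to C2, C5–OAc, C6–OPMB | CC(C)=CCC[C@@](C)(O[Si](CC)(CC)CC)[C@H](CC/C(C)=C\CC/C(C)=C/COCc1ccc(OC)cc1)C/C=C(\CO[Si](C)(C)C(C)(C)C)COC(C)=O | intermediate
28 | C6 allylic alcohol: 27 with the PMB group removed | CC(C)=CCC[C@@](C)(O[Si](CC)(CC)CC)[C@H](CC/C(C)=C\CC/C(C)=C/CO)C/C=C(\CO[Si](C)(C)C(C)(C)C)COC(C)=O | intermediate
29 | C6 methanesulfonate of 28 (not isolated) | CC(C)=CCC[C@@](C)(O[Si](CC)(CC)CC)[C@H](CC/C(C)=C\CC/C(C)=C/COS(C)(=O)=O)C/C=C(\CO[Si](C)(C)C(C)(C)C)COC(C)=O | intermediate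
30 | C6 allylic bromide | CC(C)=CCC[C@@](C)(O[Si](CC)(CC)CC)[C@H](CC/C(C)=C\CC/C(C)=C/CBr)C/C=C(\CO[Si](C)(C)C(C)(C)C)COC(C)=O | intermediate
31 | C6 allylic phenyl sulfone with C5–OAc | CC(C)=CCC[C@@](C)(O[Si](CC)(CC)CC)[C@H](CC/C(C)=C\CC/C(C)=C/CS(=O)(=O)c1ccccc1)C/C=C(\CO[Si](C)(C)C(C)(C)C)COC(C)=O | intermediate
32 | C5 allylic alcohol: 31 with the acetate removed | CC(C)=CCC[C@@](C)(O[Si](CC)(CC)CC)[C@H](CC/C(C)=C\CC/C(C)=C/CS(=O)(=O)c1ccccc1)C/C=C(\CO[Si](C)(C)C(C)(C)C)CO | intermediate
33 | C5 methanesulfonate of 32 (not isolated) | CC(C)=CCC[C@@](C)(O[Si](CC)(CC)CC)[C@H](CC/C(C)=C\CC/C(C)=C/CS(=O)(=O)c1ccccc1)C/C=C(\CO[Si](C)(C)C(C)(C)C)COS(C)(=O)=O | intermediate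
34 | C5 allylic bromide with C6 sulfone | CC(C)=CCC[C@@](C)(O[Si](CC)(CC)CC)[C@H](CC/C(C)=C\CC/C(C)=C/CS(=O)(=O)c1ccccc1)C/C=C(\CO[Si](C)(C)C(C)(C)C)CBr | intermediate
35 | macrocyclic sulfone: 14-membered ring, PhSO2 on C6 (epimers), C4–CH2OTBS cis to C2, 7E, 11Z, C15–OTES, (1R,15R) | CC(C)=CCC[C@@](C)(O[Si](CC)(CC)CC)[C@H]1C/C=C(\CO[Si](C)(C)C(C)(C)C)CC(S(=O)(=O)c2ccccc2)/C=C(\C)CC/C=C(/C)CC1 | intermediate
36 | bis-silyl ether of the target: C4–CH2OTBS, C15–OTES | CC(C)=CCC[C@@](C)(O[Si](CC)(CC)CC)[C@H]1C/C=C(\CO[Si](C)(C)C(C)(C)C)CC/C=C(\C)CC/C=C(/C)CC1 | intermediate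
37 | (2R)-2-[(1R,3Z,7E,11Z)-4-(hydroxymethyl)-8,12-dimethylcyclotetradeca-3,7,11-trien-1-yl]-6-methylhept-5-en-2-ol | CC(C)=CCC[C@@](C)(O)[C@H]1C/C=C(\CO)CC/C=C(\C)CC/C=C(/C)CC1 | target

## Step count, longest sequence and weakest steps

Total: 28 steps. Longest linear sequence: 22 steps (geraniol 1 → 8 → 9 → 11 → 14 → 15 → 17, then steps 13–28).

The three steps most likely to fail are steps 2, 18 and 26.

Risk at step 2. The cuprate has to attack a carbon next to a quaternary centre, and MgBr2 can divert the trisubstituted epoxide to a bromohydrin or a Meinwald-rearranged carbonyl compound. The fallback sets out from 2 and comes back at 4. It replaces the copper reagent by an acetylide SN2 opening on the O-protected epoxide, so that no free alkoxide (and no Payne shift) is present. Silylation of 2 (TBSCl, imidazole) gives the epoxy silyl ether F1. Lithium acetylide–ethylenediamine in DMSO opens F1 at the same non-quaternary carbon with inversion to give the alkynyl carbinol F2. Lindlar semihydrogenation (H2, Pd/CaCO3/Pb, quinoline) converts F2 into the vinyl carbinol silyl ether F3. TBAF then returns diol 4.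

Risk at step 18. Alkylidene malonates are strong Michael acceptors, so hydride may add 1,4 or over-reduce. The fallback sets out from 21 and comes back at 25. It builds the same symmetrical diol by a Wittig reaction with a symmetrical ketone instead of an ester reduction, so there is again no alkene geometry to control. Alcohol 21 is converted with I2, PPh3 and imidazole into the C3 iodide F4. Heating F4 with PPh3 in MeCN gives the phosphonium iodide F5. The ylide from F5 (KHMDS, THF, −78 °C) reacts with 2,2-dimethyl-1,3-dioxan-5-one to give the 5-alkylidene-1,3-dioxane F6. Brief PPTS/MeOH treatment removes the acetonide and returns diol 25 for the lipase step.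

Risk at step 26. The SN2 macrocyclisation can lose material to oligomers or elimination. The fallback sets out from 32 and comes back at 35. It uses a palladium-templated closure with a soft nucleophile in place of a strong-base SN2 reaction. Treating 32 with LiHMDS (3 equiv) and methyl chloroformate acylates the C5 oxygen and the C6 sulfonyl carbanion, giving the carbonate sulfonyl ester F7. Pd(PPh3)4/dppe in refluxing THF with slow addition ionises the allylic carbonate, and the sulfonyl-ester enolate formed by the released methoxide attacks the π-allyl terminus C5 (Tsuji–Trost macrocyclisation). This gives the macrocyclic sulfonyl ester F8. Krapcho demethoxycarbonylation (LiCl, wet DMSO, 140 °C) returns the macrocyclic sulfone 35.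

## Further compounds

F1 | step 2 | tert-butyl(dimethyl){[(2R,3R)-3-methyl-3-(4-methylpent-3-en-1-yl)oxiran-2-yl]methoxy}silane | CC(C)=CCC[C@@]1(C)O[C@@H]1CO[Si](C)(C)C(C)(C)C
F2 | step 2 | (3S,4R)-3-({[tert-butyl(dimethyl)silyl]oxy}methyl)-4,8-dimethylnon-7-en-1-yn-4-ol | CC(C)=CCC[C@@](C)(O)[C@H](CO[Si](C)(C)C(C)(C)C)C#C
F3 | step 2 | (3S,4R)-3-({[tert-butyl(dimethyl)silyl]oxy}methyl)-4,8-dimethylnona-1,7-dien-4-ol | CC(C)=CCC[C@@](C)(O)[C@H](CO[Si](C)(C)C(C)(C)C)C=C
F4 | step 18 | C3 iodide: 21 with I in place of OH | CC(C)=CCC[C@@](C)(O[Si](CC)(CC)CC)[C@H](CC/C(C)=C\CC/C(C)=C/COCc1ccc(OC)cc1)CCI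
F5 | step 18 | C3 triphenylphosphonium iodide from F4 | CC(C)=CCC[C@@](C)(O[Si](CC)(CC)CC)[C@H](CC/C(C)=C\CC/C(C)=C/COCc1ccc(OC)cc1)CC[P+](c1ccccc1)(c1ccccc1)c1ccccc1.[I-]
F6 | step 18 | 5-alkylidene-2,2-dimethyl-1,3-dioxane (acetonide of 25) | CC(C)=CCC[C@@](C)(O[Si](CC)(CC)CC)[C@H](CC/C(C)=C\CC/C(C)=C/COCc1ccc(OC)cc1)CC=C1COC(C)(C)OC1
F7 | step 26 | 32 with a methyl carbonate on the C5 oxygen and CO2Me on C6 (C6 epimers) | CC(C)=CCC[C@@](C)(O[Si](CC)(CC)CC)[C@H](CC/C(C)=C\CC/C(C)=C/C(C(=O)OC)S(=O)(=O)c1ccccc1)C/C=C(\CO[Si](C)(C)C(C)(C)C)COC(=O)OC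
F8 | step 26 | macrocyclic sulfone 35 with an additional CO2Me on C6 | CC(C)=CCC[C@@](C)(O[Si](CC)(CC)CC)[C@H]1C/C=C(\CO[Si](C)(C)C(C)(C)C)CC(C(=O)OC)(S(=O)(=O)c2ccccc2)/C=C(\C)CC/C=C(/C)CC1
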